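**Plan**
- **Cuts.** With the ester carbonyl as C1, the retrosynthesis cuts C6–OMe and C6–O(peroxide) first, taking the ketal back to a γ-hydroperoxy enone. It then cuts C4=C5 (cross-metathesis) and finally C2–C3 (acetate addition).
- **Enabling feature.** Ring carbon C3 of the 3,6-dihydro-1,2-dioxine bears only H, a ring peroxide oxygen, the ring alkene carbon C4 and the side-chain CH2 (C2). This is the pattern left when an acetate nucleophile adds to the peroxide-stabilised allyl cation at the oxidation level of acrolein.
- **Forward order.** A C3 peroxyacetal and a C2 ketene acetal give the five-carbon β-silylperoxy ester. Metathesis with a C19 vinyl ketone forms C4=C5 and brings in C5–C22. The only ring closes last, when the freed OOH attacks the C6 ketone after E→Z photoisomerisation, and methanol then fixes the ketal.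
- **Stereochemistry.** C3 comes from a chiral counter-anion in the C2–C3 bond formation. C6 is relayed from C3 in a reversible ketalisation (OMe pseudoaxial by the anomeric effect, both carbon chains pseudoequatorial), and the epimer is removed by chromatography.

Key step: step 4

Assumption: the sense of induction of a confined IDPi anion on an acyclic peroxycarbenium ion cannot be predicted, so the catalyst antipode (both come from commercial BINOL) is fixed after a first sample of the key product has been correlated, by O–O reduction, with the known β-hydroxy ester.

Step 1
Reactants: 1 acrolein dimethyl acetal (3,3-dimethoxyprop-1-ene); 2 hydrogen peroxide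
Product: 3 (±)-3-hydroperoxy-3-methoxyprop-1-ene (1-methoxyallyl hydroperoxide)
Conditions: dried ethereal H2O2 (5 equiv), Amberlyst-15 (cat.), Et2O, 0 °C, short contact; filter; wash with aq NaHCO3 and brine; keep as a dried solution behind a shield, never concentrate to dryness
Reagents that add atoms: none
Why: Acid-catalysed SN1-type acetal exchange (perhydrolysis), in which one methoxy group leaves easily with help from the other oxygen and the vinyl group, excess H2O2 captures the acetal carbon, and a second exchange should be much slower at 0 °C because a hydroperoxy group supports ionisation less well than methoxy; the new centre is racemic, which is harmless because it is erased in step 4.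

Step 2
Reactants: 3 (±)-3-hydroperoxy-3-methoxyprop-1-ene
Product: 4 (±)-triethyl[(1-methoxyprop-2-en-1-yl)peroxy]silane
Conditions: Et3SiCl, imidazole, CH2Cl2–Et2O, 0 °C; chromatography on silica
Reagents that add atoms: triethylsilyl chloride, CC[Si](Cl)(CC)CC
Why: Standard O-silylation of a hydroperoxide, which is more acidic and more nucleophilic than an alcohol, under a weak base at 0 °C that should not start a Kornblum–DeLaMare-type fragmentation; triethylsilyl peroxides as a class tolerate chromatography.

Step 3
Reactants: 5 methyl acetate
Product: 7 tert-butyl[(1-methoxyethenyl)oxy]dimethylsilane, via lithium enolate 6 (not isolated)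
Conditions: LDA, THF, −78 °C; TBSCl, DMPU, −78 °C → rt; pentane extraction, distillation
Reagents that add atoms: tert-butyldimethylsilyl chloride, CC(C)(C)[Si](C)(C)Cl (the lithium of 6 only comes from LDA, [Li+].CC(C)[N-]C(C)C)
Why: Kinetic ester enolisation and O-silylation of 6, the standard preparation of silyl ketene acetals, in which the bulky chlorosilane and the polar cosolvent favour O- over C-silylation.

Step 4
Reactants: 4 (±)-triethyl[(1-methoxyprop-2-en-1-yl)peroxy]silane; 7 tert-butyl[(1-methoxyethenyl)oxy]dimethylsilane
Product: 10 methyl (3S)-3-[(triethylsilyl)peroxy]pent-4-enoate, via peroxycarbenium ion 8 (not isolated), via O-silylated ester cation 9 (not isolated)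
Conditions: BINOL-derived imidodiphosphorimidate (IDPi) acid with N-triflyl core and bulky 3,3'-aryl groups (3 mol %), 7 (1.5 equiv), toluene, −80 °C, strictly anhydrous; then aq NaHCO3
Reagents that add atoms: none
Why: Proposed new method: the IDPi acid is first silylated by 7, and the resulting silylium/IDPi pair silylates the methoxy oxygen of 4, expels the silyl methyl ether and leaves the planar allylic cation 8 lying against the chiral anion, so both enantiomers of 4 drain into one intermediate and the whole racemate can be converted. Ketene acetal 7 then attacks C3 of 8 through an open Mukaiyama-type transition state to form the C2–C3 bond, and cation 9 hands its TBS group to the next molecule of 4, which frees 10 and keeps the silylium cycle running. The closest known reactions are the racemic Lewis-acid coupling of silyl ketene acetals with monoperoxyacetals to 3-peroxyalkanoates and the IDPi-catalysed enantioselective addition of silyl nucleophiles to oxocarbenium ions released from acetals; what is untested is chiral-anion control over a cation stabilised by a peroxide oxygen. No ring closes in this step. The single new stereocentre, C3, is controlled only by the confined anion, which must leave the Si face of C3 open to give 3S. Three selectivities are needed: loss of OMe rather than OOSiEt3, secured by the higher basicity and lower hindrance of the methoxy oxygen; attack at C3 rather than at the allylic terminus C5, secured by the concentration of charge on the oxygen-bearing carbon; and C–C bond formation ahead of O–O heterolysis, secured by the low temperature and the non-nucleophilic anion.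

Step 5
Reactants: 11 heptadecanoic acid
Product: 13 N-methoxy-N-methylheptadecanamide, via acyl imidazole 12 (not isolated)
Conditions: CDI, CH2Cl2, rt; then MeNH(OMe)·HCl, rt
Reagents that add atoms: N,O-dimethylhydroxylamine hydrochloride, CNOC.Cl (the imidazolyl group of 12 only comes from 1,1'-carbonyldiimidazole, O=C(n1ccnc1)n1ccnc1)
Why: Weinreb amide formation by carboxylic acid activation as 12 and aminolysis, a routine acyl transfer with no competing functionality.

Step 6
Reactants: 13 N-methoxy-N-methylheptadecanamide
Product: 15 nonadec-1-en-3-one, via magnesium chelate 14 (not isolated)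
Conditions: vinylmagnesium bromide, THF, 0 °C; inverse quench into cold 1 M HCl; store cold with a trace of BHT
Reagents that add atoms: vinylmagnesium bromide, C=C[Mg]Br
Why: Weinreb ketone synthesis, in which chelate 14 blocks a second addition and the acidic inverse quench protonates the released amine before it can add to the new vinyl ketone in a conjugate sense.

Step 7
Reactants: 10 methyl (3S)-3-[(triethylsilyl)peroxy]pent-4-enoate; 15 nonadec-1-en-3-one
Product: 16 methyl (3S,4E)-6-oxo-3-[(triethylsilyl)peroxy]docos-4-enoate
Conditions: Hoveyda–Grubbs II (5 mol %), 15 (2 equiv), CH2Cl2, 40 °C, argon sparge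
Reagents that add atoms: none
Why: Olefin cross-metathesis of an allylic-oxygenated terminal alkene with an electron-poor vinyl ketone, in which neither partner homodimerises readily, loss of ethene drives the exchange, the conjugated product is formed as the E isomer, peroxide O–O bonds are known to survive ruthenium carbenes, and C3 is not touched.

Step 8
Reactants: 16 methyl (3S,4E)-6-oxo-3-[(triethylsilyl)peroxy]docos-4-enoate
Product: 17 methyl (3S,4E)-3-hydroperoxy-6-oxodocos-4-enoate
Conditions: 48% aq HF, MeCN, 0 °C
Reagents that add atoms: none
Why: Acidic fluoride cleavage of the O–Si bond, chosen because non-basic conditions avoid deprotonation at C3 (γ to the enone) and therefore avoid elimination, Kornblum–DeLaMare fragmentation and loss of configuration.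

Step 9
Reactants: 17 methyl (3S,4E)-3-hydroperoxy-6-oxodocos-4-enoate
Product: 20 methyl [(3S,6S)-6-hexadecyl-6-methoxy-3,6-dihydro-1,2-dioxin-3-yl]acetate, via Z-hydroperoxy enone 18 (not isolated), via dioxinol 19 (not isolated)
Conditions: hν (medium-pressure Hg lamp, Pyrex, λ > 300 nm), degassed MeOH, rt; then p-TsOH·H2O (cat.), MeOH, rt, dark; solid NaHCO3; chromatography on silica
Reagents that add atoms: methanol, CO
Why: Enone E→Z photoisomerisation, 6-exo-trig hemiketalisation and acid-catalysed ketalisation, the established path from γ-hydroperoxy enones to 3-alkoxy-1,2-dioxines: only 18 can reach its own ketone, so closure to 19 drains the photoequilibrium, and the reversible exchange of OH for OMe at C6 is steered by the fixed C3 centre towards the 6S epimer, which alone has the methoxy group pseudoaxial (anomeric effect) with both carbon chains pseudoequatorial on the half-chair, any 6R epimer being removed on silica.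

**Compound list**
1 | acrolein dimethyl acetal (3,3-dimethoxyprop-1-ene) | C=CC(OC)OC | starting material
2 | hydrogen peroxide | OO | starting material
3 | (±)-3-hydroperoxy-3-methoxyprop-1-ene | C=CC(OC)OO | intermediate
4 | (±)-triethyl[(1-methoxyprop-2-en-1-yl)peroxy]silane | C=CC(OC)OO[Si](CC)(CC)CC | intermediate
5 | methyl acetate | CC(=O)OC | starting material
6 | lithium 1-methoxyethenolate (lithium enolate of methyl acetate) | [Li+].[O-]C(=C)OC | intermediate
7 | tert-butyl[(1-methoxyethenyl)oxy]dimethylsilane | C=C(OC)O[Si](C)(C)C(C)(C)C | intermediate
8 | 1-[(triethylsilyl)peroxy]allyl cation (peroxycarbenium ion, paired with the chiral IDPi anion) | C=CC=[O+]O[Si](CC)(CC)CC | intermediate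
9 | carbonyl-O-TBS-silylated cation of ester 10 (3S) | C=C[C@H](CC(OC)=[O+][Si](C)(C)C(C)(C)C)OO[Si](CC)(CC)CC | intermediate
10 | methyl (3S)-3-[(triethylsilyl)peroxy]pent-4-enoate | C=C[C@H](CC(=O)OC)OO[Si](CC)(CC)CC | intermediate
11 | heptadecanoic acid | CCCCCCCCCCCCCCCCC(=O)O | starting material
12 | 1-(1H-imidazol-1-yl)heptadecan-1-one | CCCCCCCCCCCCCCCCC(=O)n1ccnc1 | intermediate
13 | N-methoxy-N-methylheptadecanamide | CCCCCCCCCCCCCCCCC(=O)N(C)OC | intermediate
14 | bromomagnesium 3-[methoxy(methyl)amino]nonadec-1-en-3-olate (chelated tetrahedral adduct) | CCCCCCCCCCCCCCCCC([O-])(C=C)N(C)OC.[Mg+2].[Br-] | intermediate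
15 | nonadec-1-en-3-one | CCCCCCCCCCCCCCCCC(=O)C=C | intermediate
16 | methyl (3S,4E)-6-oxo-3-[(triethylsilyl)peroxy]docos-4-enoate | CCCCCCCCCCCCCCCCC(=O)/C=C/[C@H](CC(=O)OC)OO[Si](CC)(CC)CC | intermediate
17 | methyl (3S,4E)-3-hydroperoxy-6-oxodocos-4-enoate | CCCCCCCCCCCCCCCCC(=O)/C=C/[C@H](CC(=O)OC)OO | intermediate
18 | methyl (3S,4Z)-3-hydroperoxy-6-oxodocos-4-enoate | CCCCCCCCCCCCCCCCC(=O)/C=C\[C@H](CC(=O)OC)OO | intermediate
19 | methyl [(3S)-6-hexadecyl-6-hydroxy-3,6-dihydro-1,2-dioxin-3-yl]acetate (both C6 anomers) | CCCCCCCCCCCCCCCCC1(O)C=C[C@H](CC(=O)OC)OO1 | intermediate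
20 | methyl [(3S,6S)-6-hexadecyl-6-methoxy-3,6-dihydro-1,2-dioxin-3-yl]acetate | CCCCCCCCCCCCCCCC[C@@]1(OC)C=C[C@H](CC(=O)OC)OO1 | target

**Totals**
Total step count: 9.
Longest linear sequence: 6 steps (1, 2, 4, 7, 8, 9).

**Steps most likely to fail**

Step 4.
- What may go wrong: the anion may shield one face of a small, conformationally mobile acyclic cation too weakly. Ionisation may occur at the wrong oxygen, attack may drift to the allylic terminus, or O–O cleavage may outrun C–C bond formation.
- Fallback: asymmetric induction is given up and the material is resolved later with known chemistry. The fallback sets out from 4 and 7. These are coupled with catalytic TMSOTf in CH2Cl2 at −78 °C, the known racemic peroxyacetal–ketene acetal coupling, to give racemic methyl 3-[(triethylsilyl)peroxy]pent-4-enoate F1.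
- Cross-metathesis of F1 with 15 as in step 7 gives racemic methyl (4E)-6-oxo-3-[(triethylsilyl)peroxy]docos-4-enoate F2. Its enone chromophore allows preparative chromatography on a polysaccharide chiral stationary phase.
- Methyl (3R,4E)-6-oxo-3-[(triethylsilyl)peroxy]docos-4-enoate F3 is set aside. The 3S enantiomer is 16, where the fallback rejoins the route.

Step 7.
- What may go wrong: turnover may be slow because both olefins are reluctant partners. The catalyst may die by reduction of the O–O bond, or the allylic double bond may migrate.
- Fallback: C4=C5 is built by carbonyl olefination instead of metathesis. The fallback sets out from 10. Ozonolysis in CH2Cl2–pyridine at −78 °C, which delivers the aldehyde without a reducing agent, gives methyl (3S)-4-oxo-3-[(triethylsilyl)peroxy]butanoate F4.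
- F4 is used at once, without base, in a Wittig reaction in CH2Cl2 at rt with the stabilised ylide 1-(triphenyl-λ5-phosphanylidene)octadecan-2-one F5. F5 is made from acyl imidazole 12 and methylenetriphenylphosphorane (2 equiv).
- The E-selective olefination comes back to the route at 16.

Step 9.
- What may go wrong: methanol may capture C6 with little facial preference. The hydroperoxide may decay under irradiation, or γ-hydrogen abstraction in the Z-enone may compete with ring closure.
- Fallback: the one-pass ketalisation is replaced by a separate-and-recycle loop. The fallback sets out from 19, whose ketalisation is accepted as unselective.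
- The 6R epimer, F6, is separated on silica and returned to catalytic p-TsOH in methanol. Reversible loss of methanol from the ketal carbon re-equilibrates C6 without touching C3.
- Repeated cycles of separation and equilibration move the material to 20, where the fallback rejoins the route.

**Further compounds**
F1 | step 4 | methyl (±)-3-[(triethylsilyl)peroxy]pent-4-enoate | C=CC(CC(=O)OC)OO[Si](CC)(CC)CC
F2 | step 4 | methyl (±)-(4E)-6-oxo-3-[(triethylsilyl)peroxy]docos-4-enoate | CCCCCCCCCCCCCCCCC(=O)/C=C/C(CC(=O)OC)OO[Si](CC)(CC)CC
F3 | step 4 | methyl (3R,4E)-6-oxo-3-[(triethylsilyl)peroxy]docos-4-enoate | CCCCCCCCCCCCCCCCC(=O)/C=C/[C@@H](CC(=O)OC)OO[Si](CC)(CC)CC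
F4 | step 7 | methyl (3S)-4-oxo-3-[(triethylsilyl)peroxy]butanoate | O=C[C@H](CC(=O)OC)OO[Si](CC)(CC)CC
F5 | step 7 | 1-(triphenyl-λ5-phosphanylidene)octadecan-2-one | CCCCCCCCCCCCCCCCC(=O)C=P(c1ccccc1)(c1ccccc1)c1ccccc1
F6 | step 9 | methyl [(3S,6R)-6-hexadecyl-6-methoxy-3,6-dihydro-1,2-dioxin-3-yl]acetate | CCCCCCCCCCCCCCCC[C@]1(OC)C=C[C@H](CC(=O)OC)OO1
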